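The data come from a simulation on assumed constants; noise was put on by code.

Count amounts before you integrate anything. Each starting material in these flasks is charged with 3.00 equiv of coupling partner. The steps thought possible are these: starting material plus partner gives target, target plus partner gives over-reaction product, second substrate plus partner gives second product, protic impurity plus partner gives quenched reagent, and two starting material give homo dimer without partner.

all flasks: starting material 0.18 M
- ash: coupling partner 3 equiv; second substrate 0.50 equiv; protic impurity 5 mM; temperature 35 °C; run made earlier
- elm: coupling partner 3 equiv; second substrate 0.50 equiv; protic impurity 7.9 mM; temperature 85 °C; run made earlier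
- zeta: coupling partner 3.00 equiv; second substrate 0.500 equiv; protic impurity 3.60 mM; temperature 130 °C; time 50 min
- gamma: coupling partner 3.00 equiv; second substrate 0.500 equiv; protic impurity 3.60 mM; temperature 100 °C; time 50 min
- epsilon: coupling partner 3.00 equiv; second substrate 0.500 equiv; protic impurity 3.60 mM; temperature 70 °C; time 50 min
- alpha: coupling partner 3.00 equiv; second substrate 0.500 equiv; protic impurity 3.60 mM; temperature 40 °C; time 50 min

| run | time / min | target / % | starting material / % |
|---|---|---|---|
| ash | 360 | 49.0 | 42.3 |
| ash | 1200 | 56.0 | 12.4 |
| ash | 2400 | 41.4 | 3.3 |
| ash | 3000 | 35.5 | 2.2 |
| ash | 4320 | 25.7 | 1.0 |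
| ash | 5760 | 18.3 | 0 |
| elm | 30.0 | 22.0 | 29.9 |
| elm | 90.0 | 8.6 | 9.8 |
| elm | 180 | 3.2 | 2.0 |
| elm | 240 | 2.2 | 0.9 |
| elm | 360 | 0 | 0.1 |
| elm | 480 | 0.1 | 0.3 |

(each reading ± 0.5 percentage points)

- a species is counted by the starting material in it: one homo dimer counts as two
- steps thought possible: 2 starting material -> homo dimer; coupling partner + protic impurity -> quenched reagent; starting material + coupling partner -> target; coupling partner + target -> over-reaction product; second substrate + coupling partner -> second product

1. the flask with the highest amount of target, in percent of the starting material charged ("all alike" if they lie within 1.5 percentage points) (zeta / gamma / epsilon / alpha / all alike)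
2. final target, as a percentage of the starting material charged, in zeta
3. final target, as a percentage of the starting material charged, in gamma
4. final target, as a percentage of the starting material charged, in epsilon
5. final target, as a percentage of the starting material charged, in alpha

A starting material carried to over-reaction product costs two partner. Pay that, the second substrate and the impurity out of the charge, and 0.480 equiv remain. This is the partner margin, the equivalents of partner left when everything that can take partner has taken it.

Now take the rate. Let r be the pseudo-first-order rate, the chance per minute that a molecule meets partner. As the steps are written, r follows the partner, so it is highest at the start. The impurity then slows it by a factor of 1.01, the second substrate by 1.20, and the road through target to over-reaction product by 5.17. Together that is 6.25.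

That slowing is finite, since the margin is positive. I therefore expect these charges, given time, to end in over-reaction product rather than target, and ash agrees, its target falling from 56.0% to 18.3%. The question is how far along that road each flask stands at 50 min.

The first reading of ash gives an average r of 0.00239 min⁻¹, and that of elm gives 0.0402 min⁻¹. Over 50 min these amount to 0.120 and 2.01 lifetimes. Alpha, at 40 °C, is warmer than ash, so it should have used more of its starting material than the 11.3% that ash's average r gives over 50 min. Elm's target is already falling, from 22.0% to 8.6%, and gamma and zeta are hotter than elm, so I expect them to hold little. My choice is therefore epsilon, between the two runs.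

The forecast also names epsilon, with 0.1% in zeta, 3% in gamma, 29% in epsilon and 13.5% in alpha, holding that “heat hurts selectivity”.

The flasks give 0.0279% in zeta, 3.47% in gamma, 33.0% in epsilon and 17.3% in alpha, so epsilon holds the most.

    2 starting material → homo dimer (k = 1.20 × 10⁻⁴ L mol⁻¹ min⁻¹, Ea = 108 kJ mol⁻¹)
    coupling partner + protic impurity → quenched reagent (k = 1.20 L mol⁻¹ min⁻¹, Ea = 67.0 kJ mol⁻¹)
    starting material + coupling partner → target (k = 0.0530 L mol⁻¹ min⁻¹, Ea = 57.0 kJ mol⁻¹)
    coupling partner + target → over-reaction product (k = 0.0650 L mol⁻¹ min⁻¹, Ea = 89.0 kJ mol⁻¹)
    second substrate + coupling partner → second product (k = 0.200 L mol⁻¹ min⁻¹, Ea = 88.0 kJ mol⁻¹)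
    (constants at 70 °C)

In zeta the margin is 16.0% of the partner charged, and 17% stands at 50.0 min, with 98.0% of the starting material in over-reaction product and 1.79% in homo dimer. The neighbouring flask, zeta with 1.80 equiv of partner, has a margin of −0.720 equiv. At 50.0 min its partner is down to 0.073% of its charge, 26% of its starting material is still there, 61.3% is over-reaction product, and its target reads 5.22%.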